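## Retrosynthetic overview

1. The target is reached from cis-decalin enone 19 by ring-A adjustment only: enone dihydroxylation (O at C2 and C3), C4 methylenation (C18), and diol oxidation to the diosphenol.
2. Ring B, the C9–C10 bond and the C5/C9/C10 stereocentres come from the key step, an anionic oxy-Cope [3,3] rearrangement of bicyclo[2.2.2]octenyl carbinol 12; the C7 enolate it delivers is methylated (C17).
3. Carbinol 12 comes from alkynylation of bicyclic ketone 6 with alkyne acid 10 (C7–C8 bond) followed by syn-methylmetalation of the alkyne (C20).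
4. Ketone 6 comes from (R)-carvone by intramolecular dienolate alkylation (C5–C6 bond); acid 10 comes from (R)-citronellic acid, which supplies C13.
5. Ring order: ring A is bought with carvone, a temporary C6–C7 bridge is added, and ring B is closed in the oxy-Cope step.

Convention and assumption: clerodane numbering is used for the decalins (ring A = C1–C5, C10; ring B = C5–C10; side chain C11–C15 with C16 on C13; C17 on C8, C18 on C4, C19 on C5, C20 on C9), β is the face of the C5 methyl, unless stated the decalins carry 19β-CH3, 10β-H, 20α-CH3, 17α-CH3 and 13R as in the target, and (R)-carvone and (R)-citronellic acid are taken as purchasable single enantiomers.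

## Route

Step 1
Reactants: 1 (R)-carvone
Product: 2 (5R)-5-(3-chloroprop-1-en-2-yl)-2-methylcyclohex-2-en-1-one (10-chlorocarvone)
Conditions: Ca(OCl)2, solid CO2, CH2Cl2/H2O, 0 °C
Reagents that add atoms: calcium hypochlorite, [Ca+2].[O-]Cl.[O-]Cl
Why: Ene-type allylic chlorination by HOCl generated in situ attacks only the electron-rich isopropenyl group (the enone alkene is deactivated) and shifts the double bond to give the 2-(chloromethyl)allyl unit, leaving the carvone stereocentre (future bridgehead C2) untouched.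

Step 2
Reactants: 2 10-chlorocarvone
Product: 3 (1S,4S)-1-methyl-8-methylidenebicyclo[2.2.2]oct-5-en-2-one
Conditions: KOtBu, t-BuOH/THF, 0 °C to rt
Reagents that add atoms: none
Why: γ-Deprotonation gives the extended dienolate, whose α-carbon displaces the allylic chloride intramolecularly (enolate alkylation; SN2 and SN2' give the same product), necessarily on the ring face carrying the side chain, so the new quaternary bridgehead (future C5 with C19) is fixed by the carvone stereocentre.

Step 3
Reactants: 3 bicyclic enone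
Product: 4 (1'S,4'S)-1'-methyl-8'-methylidenespiro[1,3-dioxolane-2,2'-bicyclo[2.2.2]oct[5]ene]
Conditions: Me3SiOCH2CH2OSiMe3, Me3SiOTf (cat.), CH2Cl2, −78 to −20 °C
Reagents that add atoms: 1,2-bis(trimethylsilyloxy)ethane, C[Si](C)(C)OCCO[Si](C)(C)C
Why: Noyori acetalisation masks the hindered ketone (future C4) as a dioxolane under non-isomerising conditions, so that only the later C7 carbonyl meets carbon nucleophiles and bases; no stereocentre changes.

Step 4
Reactants: 4 ketal diene
Product: 6 (1'S,4'S)-1'-methylspiro[1,3-dioxolane-2,2'-bicyclo[2.2.2]oct[5]en]-8'-one, via diol 5 (not isolated)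
Conditions: OsO4 (cat.), NaIO4, 2,6-lutidine, dioxane/H2O, rt
Reagents that add atoms: sodium periodate, [Na+].[O-]I(=O)(=O)=O
Why: Lemieux–Johnson oxidative cleavage, in which OsO4 dihydroxylates the exposed 1,1-disubstituted exocyclic alkene in preference to the ring alkene flanked by the quaternary bridgehead and the dioxolane, and NaIO4 cleaves the diol to the ketone (future C7) without creating a lasting stereocentre.

Step 5
Reactants: 7 (R)-citronellic acid
Product: 9 (3R)-3-methyl-6-oxohexanoic acid, via ozonide 8 (not isolated)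
Conditions: O3, CH2Cl2, −78 °C; then PPh3, −78 °C to rt
Reagents that add atoms: ozone, [O-][O+]=O
Why: Ozonolysis with reductive work-up cleaves the trisubstituted alkene to the aldehyde, the 3R centre (future C13) being remote and untouched.

Step 6
Reactants: 9 aldehyde acid
Product: 10 (3R)-3-methylhept-6-ynoic acid
Conditions: dimethyl (1-diazo-2-oxopropyl)phosphonate, K2CO3, MeOH, 0 °C to rt; dilute HCl work-up
Reagents that add atoms: dimethyl (1-diazo-2-oxopropyl)phosphonate, COP(=O)(OC)C(=[N+]=[N-])C(C)=O
Why: Ohira–Bestmann (Seyferth–Gilbert) homologation turns the aldehyde into the terminal alkyne (future C9≡C8) under mild carbonate conditions that cannot affect the remote stereocentre.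

Step 7
Reactants: 6 keto ketal; 10 alkyne acid
Product: 11 (3R)-7-[(1'S,4'S,8'R)-8'-hydroxy-1'-methylspiro[1,3-dioxolane-2,2'-bicyclo[2.2.2]oct[5]en]-8'-yl]-3-methylhept-6-ynoic acid
Conditions: 10 (1.3 equiv), n-BuLi (2.6 equiv), THF, −78 to 0 °C; then 6, −78 to −20 °C; cold dilute HCl to pH 4
Reagents that add atoms: none
Why: 1,2-Addition of the lithium acetylide of the carboxylate dianion (alkynylation) occurs on the carbonyl face next to the flat C5'=C6' bridge rather than the face next to the CH2–C(ketal) bridge, setting the carbinol centre with the alkynyl group syn to the ring alkene as the rearrangement requires.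

Step 8
Reactants: 11 propargylic alcohol acid
Product: 12 (3R,6Z)-7-[(1'S,4'S,8'R)-8'-hydroxy-1'-methylspiro[1,3-dioxolane-2,2'-bicyclo[2.2.2]oct[5]en]-8'-yl]-3,6-dimethylhept-6-enoic acid
Conditions: MeMgBr (5 equiv), Fe(acac)3 (20 mol %), THF, −20 °C to rt; cold dilute HCl to pH 4
Reagents that add atoms: methylmagnesium bromide, C[Mg]Br
Why: Alkoxide-directed Fe-catalysed carbomagnesiation adds CH3 and Mg syn across the alkyne with CH3 on the carbon remote from the carbinol, so protonation of the vinylmagnesium on work-up leaves the (Z)-trisubstituted alkene with the side chain cis and the new methyl (future C20) trans to the carbinol carbon.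

Step 9
Reactants: 12 (Z)-alkenyl carbinol acid
Product: 15 methyl 4,4-ethylenedioxy-7-oxo-18-norcleroda-1-en-15-oate (8α-methyl), via dipotassium enolate 13 (not isolated), via 8-epi ketone 14 (not isolated)
Conditions: KH (2.3 equiv), 18-crown-6, THF, 0 to 40 °C; MeI, 0 °C to rt; evaporate; NaOMe (cat.), MeOH, rt
Reagents that add atoms: iodomethane, CI
Why: The anionic oxy-Cope [3,3]-sigmatropic rearrangement through the boat transition state enforced by the bicycle forms the C9–C10 bond and ring B suprafacially, giving the cis ring fusion (C19 and H10 syn) and, from the (Z)-alkene, C11 syn and C20 anti to H10 at the new quaternary C9, after which MeI C-methylates the C7 enolate at C8 and O-methylates the carboxylate, and methoxide is expected to equilibrate C8 mainly to the equatorial 8α-methyl epimer (cis to C20; estimated about 5:1, minor epimer separated and re-equilibrated).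

Step 10
Reactants: 15 keto ester
Product: 16 methyl 4,4-ethylenedioxy-7β-hydroxy-18-norcleroda-1-en-15-oate
Conditions: SmI2, THF/H2O, 0 °C to rt
Reagents that add atoms: none
Why: Single-electron (ketyl) reduction by SmI2 with water as proton source gives the thermodynamically preferred equatorial 7β-alcohol, trans to the equatorial 8α-methyl, whereas a hydride would enter equatorially because the axial face is blocked by the axial C20 methyl and C4.

Step 11
Reactants: 16 7β-alcohol
Product: 17 methyl 7β-acetoxy-4,4-ethylenedioxy-18-norcleroda-1-en-15-oate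
Conditions: Ac2O, pyridine, 4-(dimethylamino)pyridine (cat.), rt
Reagents that add atoms: acetic anhydride, CC(=O)OC(C)=O
Why: Nucleophile-catalysed acylation (esterification) of the secondary alcohol proceeds with retention at C7.

Step 12
Reactants: 17 acetate ketal
Product: 19 methyl 7β-acetoxy-4-oxo-18-norcleroda-2-en-15-oate, via non-conjugated enone 18 (not isolated)
Conditions: p-toluenesulfonic acid monohydrate (cat.), acetone/H2O, 45 °C; then 1,8-diazabicyclo[5.4.0]undec-7-ene (cat.), CH2Cl2, rt
Reagents that add atoms: water, O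
Why: Acid-catalysed acetal hydrolysis frees the C4 ketone and base-catalysed prototropic isomerisation moves the β,γ double bond into conjugation (C2=C3), the acetate, the ester and all stereocentres being unaffected.

Step 13
Reactants: 19 enone
Product: 20 methyl 7β-acetoxy-2β,3β-dihydroxy-4-oxo-18-norclerodan-15-oate
Conditions: OsO4 (cat.), N-methylmorpholine N-oxide, citric acid, t-BuOH/H2O, rt
Reagents that add atoms: N-methylmorpholine N-oxide, C[N+]1([O-])CCOCC1; water, O
Why: Upjohn syn-dihydroxylation of the enone (citric acid speeds turnover for the electron-poor alkene) occurs on the β face away from the axial C9 substituent, and the two new carbinol centres are transient because both are oxidised in step 15.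

Step 14
Reactants: 20 keto diol
Product: 21 methyl 7β-acetoxy-2β,3β-dihydroxycleroda-4(18)-en-15-oate
Conditions: Zn, CH2Br2, TiCl4, THF/CH2Cl2, 0 °C to rt
Reagents that add atoms: dibromomethane, BrCBr
Why: Lombardo methylenation with the non-basic gem-dizinc/titanium reagent converts the hindered, chelating α-hydroxy ketone into the exocyclic alkene (C18) without touching the acetate or methyl ester or epimerising any centre.

Step 15
Reactants: 21 methylene diol
Product: 24 methyl (5S,7S,8S,9R,10R,13R)-7-acetoxy-2-hydroxy-3-oxocleroda-1,4(18)-dien-15-oate (target), via ketol 22 (not isolated), via dione 23 (not isolated)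
Conditions: IBX, DMSO, rt
Reagents that add atoms: none
Why: IBX oxidises the allylic carbinol and then the α-ketol without C–C cleavage, and the resulting 2,3-dione, which has α-hydrogens only at C1, enolises to the conjugated diosphenol that is the target, the six remaining stereocentres being untouched.

## Compound list

1 | (R)-(−)-carvone, (5R)-2-methyl-5-(prop-1-en-2-yl)cyclohex-2-en-1-one | CC1=CC[C@H](CC1=O)C(C)=C | starting material
2 | (5R)-5-(3-chloroprop-1-en-2-yl)-2-methylcyclohex-2-en-1-one | CC1=CC[C@H](CC1=O)C(=C)CCl | intermediate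
3 | (1S,4S)-1-methyl-8-methylidenebicyclo[2.2.2]oct-5-en-2-one | C[C@]12C=C[C@H](CC1=O)C(=C)C2 | intermediate
4 | (1'S,4'S)-1'-methyl-8'-methylidenespiro[1,3-dioxolane-2,2'-bicyclo[2.2.2]oct[5]ene] | C[C@]12C=C[C@H](CC13OCCO3)C(=C)C2 | intermediate
5 | (1'S,4'S,8'S)-8'-(hydroxymethyl)-1'-methylspiro[1,3-dioxolane-2,2'-bicyclo[2.2.2]oct[5]en]-8'-ol (configuration at C8' of no consequence) | C[C@]12C=C[C@H](CC13OCCO3)[C@](O)(CO)C2 | intermediate (not isolated)
6 | (1'S,4'S)-1'-methylspiro[1,3-dioxolane-2,2'-bicyclo[2.2.2]oct[5]en]-8'-one | C[C@]12C=C[C@H](CC13OCCO3)C(=O)C2 | intermediate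
7 | (R)-(+)-citronellic acid, (3R)-3,7-dimethyloct-6-enoic acid | CC(C)=CCC[C@@H](C)CC(O)=O | starting material
8 | (3R)-5-(5,5-dimethyl-1,2,4-trioxolan-3-yl)-3-methylpentanoic acid (ozonide, both epimers at the ring carbon) | CC1(C)OOC(CC[C@@H](C)CC(O)=O)O1 | intermediate (not isolated)
9 | (3R)-3-methyl-6-oxohexanoic acid | O=CCC[C@@H](C)CC(O)=O | intermediate
10 | (3R)-3-methylhept-6-ynoic acid | C#CCC[C@@H](C)CC(O)=O | intermediate
11 | (3R)-7-[(1'S,4'S,8'R)-8'-hydroxy-1'-methylspiro[1,3-dioxolane-2,2'-bicyclo[2.2.2]oct[5]en]-8'-yl]-3-methylhept-6-ynoic acid (alkynyl syn to the C5'=C6' bridge) | C[C@]12C=C[C@H](CC13OCCO3)[C@@](O)(C#CCC[C@@H](C)CC(O)=O)C2 | intermediate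
12 | (3R,6Z)-7-[(1'S,4'S,8'R)-8'-hydroxy-1'-methylspiro[1,3-dioxolane-2,2'-bicyclo[2.2.2]oct[5]en]-8'-yl]-3,6-dimethylhept-6-enoic acid | C[C@]12C=C[C@H](CC13OCCO3)[C@@](O)(/C=C(/C)CC[C@@H](C)CC(O)=O)C2 | intermediate
13 | dipotassium 4,4-ethylenedioxy-7-oxido-18-norcleroda-1,7-dien-15-oate (C7 enolate, carboxylate) | C12(OCCO1)CC=C[C@@H]3[C@@](C)(CC[C@@H](C)CC(=O)[O-])C=C([O-])C[C@]23C.[K+].[K+] | intermediate (not isolated)
14 | methyl 4,4-ethylenedioxy-7-oxo-18-norcleroda-1-en-15-oate, 8β-methyl epimer | C12(OCCO1)CC=C[C@@H]3[C@@](C)(CC[C@@H](C)CC(=O)OC)[C@@H](C)C(=O)C[C@]23C | intermediate (not isolated)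
15 | methyl 4,4-ethylenedioxy-7-oxo-18-norcleroda-1-en-15-oate (8α-methyl) | C12(OCCO1)CC=C[C@@H]3[C@@](C)(CC[C@@H](C)CC(=O)OC)[C@H](C)C(=O)C[C@]23C | intermediate
16 | methyl 4,4-ethylenedioxy-7β-hydroxy-18-norcleroda-1-en-15-oate | C12(OCCO1)CC=C[C@@H]3[C@@](C)(CC[C@@H](C)CC(=O)OC)[C@H](C)[C@@H](O)C[C@]23C | intermediate
17 | methyl 7β-acetoxy-4,4-ethylenedioxy-18-norcleroda-1-en-15-oate | C12(OCCO1)CC=C[C@@H]3[C@@](C)(CC[C@@H](C)CC(=O)OC)[C@H](C)[C@@H](OC(C)=O)C[C@]23C | intermediate
18 | methyl 7β-acetoxy-4-oxo-18-norcleroda-1-en-15-oate | O=C1CC=C[C@@H]2[C@@](C)(CC[C@@H](C)CC(=O)OC)[C@H](C)[C@@H](OC(C)=O)C[C@]12C | intermediate (not isolated)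
19 | methyl 7β-acetoxy-4-oxo-18-norcleroda-2-en-15-oate | O=C1C=CC[C@@H]2[C@@](C)(CC[C@@H](C)CC(=O)OC)[C@H](C)[C@@H](OC(C)=O)C[C@]12C | intermediate
20 | methyl 7β-acetoxy-2β,3β-dihydroxy-4-oxo-18-norclerodan-15-oate | O=C1[C@@H](O)[C@@H](O)C[C@@H]2[C@@](C)(CC[C@@H](C)CC(=O)OC)[C@H](C)[C@@H](OC(C)=O)C[C@]12C | intermediate
21 | methyl 7β-acetoxy-2β,3β-dihydroxycleroda-4(18)-en-15-oate | C=C1[C@@H](O)[C@@H](O)C[C@@H]2[C@@](C)(CC[C@@H](C)CC(=O)OC)[C@H](C)[C@@H](OC(C)=O)C[C@]12C | intermediate
22 | methyl 7β-acetoxy-2β-hydroxy-3-oxocleroda-4(18)-en-15-oate | C=C1C(=O)[C@@H](O)C[C@@H]2[C@@](C)(CC[C@@H](C)CC(=O)OC)[C@H](C)[C@@H](OC(C)=O)C[C@]12C | intermediate (not isolated)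
23 | methyl 7β-acetoxy-2,3-dioxocleroda-4(18)-en-15-oate | C=C1C(=O)C(=O)C[C@@H]2[C@@](C)(CC[C@@H](C)CC(=O)OC)[C@H](C)[C@@H](OC(C)=O)C[C@]12C | intermediate (not isolated)
24 | methyl (5S,7S,8S,9R,10R,13R)-7-acetoxy-2-hydroxy-3-oxocleroda-1,4(18)-dien-15-oate (CNP0180040.1) | C=C1C(=O)C(O)=C[C@@H]2[C@@](C)(CC[C@@H](C)CC(=O)OC)[C@H](C)[C@@H](OC(C)=O)C[C@]12C | target

## Step count and weak points

Total steps: 15. Longest linear sequence: 13 (steps 1–4 and 7–15, from (R)-carvone); steps 5–6 make the side-chain alkyne from (R)-citronellic acid.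

The three steps most likely to fail:

Step 8, because the Fe-catalysed carbomagnesiation has to work on a hindered tertiary propargylic alkoxide that also carries a magnesium carboxylate. The fallback sets out from 11: copper-catalysed syn-hydroboration (CuCl, NaOtBu, 4,5-bis(diphenylphosphino)-9,9-dimethylxanthene, B2pin2, MeOH, THF) places boron on the alkyne carbon remote from the carbinol and hydrogen on the near carbon, giving the (Z)-alkenyl pinacolboronate F1. A Suzuki–Miyaura methylation (MeI, Pd(dppf)Cl2, Cs2CO3, DMF; then aqueous LiOH to cleave any methyl ester formed) then replaces boron by methyl with retention and comes back to the route at 12.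

Step 9, because the anionic oxy-Cope rearrangement must create the quaternary C9 next to C10 and the quaternary C5, and the alkoxide may fragment or the enolate may methylate on oxygen. The fallback sets out from 12: esterification with Me3SiCHN2 gives the methyl ester F2, silylation of the tertiary alcohol (Me3SiOTf, 2,6-lutidine) gives the trimethylsilyl ether F3, and heating (toluene, sealed tube, about 200 °C) effects the neutral siloxy-Cope rearrangement through the same boat geometry to the trimethylsilyl enol ether F4. Methylation at C8 with MeI and anhydrous benzyltrimethylammonium fluoride, then NaOMe in MeOH, comes back to the route at 15.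

Step 10, because the SmI2 reduction must deliver the equatorial 7β-alcohol. The fallback sets out from 15: NaBH4 in MeOH gives mainly the axial 7α-alcohol F5, which is epimerised at the carbinol carbon by reversible hydrogen transfer with Ru(CO)2Cl(η5-C5Ph5) and KOtBu (both catalytic) in toluene to the more stable equatorial alcohol, coming back to the route at 16.

Further compounds

F1 | step 8 | (3R,6Z)-7-[(1'S,4'S,8'R)-8'-hydroxy-1'-methylspiro[1,3-dioxolane-2,2'-bicyclo[2.2.2]oct[5]en]-8'-yl]-3-methyl-6-(4,4,5,5-tetramethyl-1,3,2-dioxaborolan-2-yl)hept-6-enoic acid | C[C@]12C=C[C@H](CC13OCCO3)[C@@](O)(/C=C(/B4OC(C)(C)C(C)(C)O4)CC[C@@H](C)CC(O)=O)C2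
F2 | step 9 | methyl (3R,6Z)-7-[(1'S,4'S,8'R)-8'-hydroxy-1'-methylspiro[1,3-dioxolane-2,2'-bicyclo[2.2.2]oct[5]en]-8'-yl]-3,6-dimethylhept-6-enoate | C[C@]12C=C[C@H](CC13OCCO3)[C@@](O)(/C=C(/C)CC[C@@H](C)CC(=O)OC)C2
F3 | step 9 | methyl (3R,6Z)-3,6-dimethyl-7-[(1'S,4'S,8'R)-1'-methyl-8'-(trimethylsilyloxy)spiro[1,3-dioxolane-2,2'-bicyclo[2.2.2]oct[5]en]-8'-yl]hept-6-enoate | C[C@]12C=C[C@H](CC13OCCO3)[C@@](O[Si](C)(C)C)(/C=C(/C)CC[C@@H](C)CC(=O)OC)C2
F4 | step 9 | methyl 4,4-ethylenedioxy-7-(trimethylsilyloxy)-18-norcleroda-1,7-dien-15-oate | C12(OCCO1)CC=C[C@@H]3[C@@](C)(CC[C@@H](C)CC(=O)OC)C=C(O[Si](C)(C)C)C[C@]23C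
F5 | step 10 | methyl 4,4-ethylenedioxy-7α-hydroxy-18-norcleroda-1-en-15-oate | C12(OCCO1)CC=C[C@@H]3[C@@](C)(CC[C@@H](C)CC(=O)OC)[C@H](C)[C@H](O)C[C@]23C
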